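## The problem

The target 24 is a sesquineolignan built on a tetrahydrofuran (O1, C2–C5). C2 carries ring B of a 2,3-dihydrobenzofuran, C3 a hydroxymethyl group (C9), C4 a hydroxyl group and C5 a 4-hydroxy-3-methoxybenzyl group (ring C); the dihydrobenzofuran (O1', C2', C3') bears the guaiacyl ring A at C2' and a hydroxymethyl group at C3'. Three electron-rich arenes must be joined through two oxygen heterocycles and six stereocentres set: C2–C5 (all S; 2,5-cis, 2,3-trans, 3,4-trans) and C2'/C3' (R,R; cis). Ring B insulates the two sets, so each needs its own source of absolute configuration; within the tetrahydrofuran, C5 can direct C2 during ring formation, C2 fixes C3 by equilibration, and C3 with C5 decides the face of C4. The cis-dihydrobenzofuran is the delicate part: it is less stable than the trans isomer, C3' epimerises while it carries an ester, and the benzylic C2'–O1' bond ionises when ring A has a free or alkylated para oxygen. The benzylic C2–O1 bond is open to acid and hydrogenolysis, the phenols to oxidation, and a C4 ketone must not enolise towards C5. The enabling feature is that C2 is bonded at once to O1, to ring B and to C3, and C3 carries C9 beside the oxygenated C4. With C9 as an ester and C4 as a ketone, C2–C3 is the bond between an aryl oxocarbenium ion (C2=O1) and the α-carbon of a β-keto ester enolate, two partners already tied through O1–C5 and released together when a 1,3-dioxolane with an exocyclic enol ether ionises.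

## Retrosynthesis

**24 back to 21 (no skeletal bond cut).** The last operations only adjust oxidation levels and protecting groups. Ring C is kept as a benzyl ether to the end (23), because one aryl benzyl ether is cleaved under conditions too mild to touch the benzylic ring C–O bonds. C9 and C4 are traced to the ester and ketone of β-keto ester 21 via hydroxy ester 22. Reducing the ketone first is preferred to reducing the ester first: C3 of 21 is freely epimerisable and can be carried into the trans hydroxy ester by dynamic kinetic resolution. The ester-first order would pass through a C3 enol whose kinetic protonation anti to the C2 aryl gives the wrong C3 epimer. The forward hydrogenation must deliver hydrogen to C4 anti to the C5 benzyl group and give 3,4-trans. The pivalates on ring A and on the C3' hydroxymethyl group fall in the same hydride step that reduces the ester (22 to 23).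

**21 back to 20 (C2–C3 cut).** The neighbouring cuts are less attractive. Cutting O1–C2 leads to an open-chain arylidene β-keto ester that must close 5-endo. Cutting C3–C4 is a Dieckmann closure under strong base next to the C5 stereocentre. Cutting C2–C3 gives the oxocarbenium ion and enolate that the 4-(methoxycarbonylmethylene)-1,3-dioxolane 20 releases on ionisation, already tethered, so the union is intramolecular and the acetal configuration of 20 is irrelevant. Compound 20 has one C–C bond and two stereocentres fewer than 21. The forward step must recombine at carbon, give the 2,5-cis ring, and leave the cis-dihydrobenzofuran untouched.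

**20 back to 8 and 19 (C2–O1, C2–O3 and O3–C4 cut).** The dioxolane is the adduct of aldehyde 19 and γ-hydroxy ynoate 8, formed by hemiacetalisation and oxa-Michael addition with no by-product. This splits the molecule into two fragments of similar size, each carrying one set of stereocentres. Any minor enantiomer of either fragment becomes a separable diastereomer at this point. The forward reaction needs only catalytic base, which both fragments tolerate once C3' no longer bears an ester.

**8 back to 1 (alkyne–ester bond, one-carbon homologation, C–N to C–O).** Ynoate 8 comes from silyl ether 7, made by carboxylating terminal alkyne 6. Alkyne 6 comes from ester 4 through aldehyde 5, and the C5 stereocentre from amino acid 1 by diazotisation with retention (2, then 3). The chiral pool is preferred to an asymmetric alkynylation of an enolisable arylacetaldehyde or to reduction of a benzylic ynone, both of which are less reliable for this substitution pattern. Compound 1 is commercial and already holds ring C, the benzylic carbon and C5.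

**19 back to 15 (C2'–C3' cut).** Aldehyde 19 is the bis-pivalate (18) of diol 17 after acetal removal, and 17 is the reduction product of cis ester 16. Ester 16 is traced to the achiral aryldiazoacetate 15 by carbenoid insertion into the benzylic ether C–H bond. This is the one disconnection that delivers the less stable cis isomer kinetically and both stereocentres from a catalyst. Closing O1'–C2' instead would run through a benzylic cation and give trans, and hydrogenating a 2,3-disubstituted benzofuran is not dependable. The ester is reduced at once so that C3' can no longer epimerise.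

**15 back to 9 and 12 (aryl–C bond, acetal, ether C–O bond).** The diazoacetate carbon is attached to aryl iodide 14 by palladium catalysis; 14 is the acetal of aldehyde 13. Ether 13 is the Mitsunobu product of 5-iodovanillin 12 and benzylic alcohol 11, which comes from vanillin 9 via pivalate 10. Compound 12 is chosen because it already carries all four ring B substituents in place: the phenol oxygen, the methoxy group, an iodide where C3' is attached, and the formyl group that becomes C2. A ring B precursor carrying the future C3' as a formyl group would need a one-carbon homologation and a late formylation.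

## Roads not taken

**Alternative 1:** The cut is C3'–C3a' of the dihydrobenzofuran, traced to a chromanone. The (S)-3-diazoflavanone A1 is irradiated in methanol; nitrogen is lost, the ring B carbon migrates from the carbonyl carbon to the carbene carbon (Wolff rearrangement), and methanol adds to the ketene to give the ring-contracted cis ester A2 with a bromide for later elaboration.
- Merits: C2' comes from established asymmetric flavanone chemistry and is a spectator of the migration. Protonation of the ketene-derived enol anti to the aryl group places the ester cis, the relationship needed. No precious metal is used.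
- Weak points: it solves rings A and B only, and the tetrahydrofuran still needs its own plan. Diazo transfer needs base, under which a flavanone can open to the chalcone and lose C2'. The bromide must still be turned into the carbon handle. The cis ester stays epimerisable until reduced.
- Comparison: this road competes with steps 11 and 12, not with the key step. Those steps reach the same kind of ester (16) in two operations from an aryl iodide that already holds the aldehyde carbon, so the Wolff route is longer. It is better in avoiding the chiral dirhodium catalyst. The chosen plan sets against this its shorter sequence and a formyl group present from the start.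

**Alternative 2:** The cuts are C3–C4 and O1–C2. Aldehyde A3, chelated by SnCl4, is attacked at C4 by the alkene of cinnamyl silyl ether A4. The ether oxygen then closes on the benzylic cation at C2 with loss of the 4-methoxybenzyl group, giving tetrahydrofuranol A5.
- Merits: it is the most convergent road. Two bonds, the ring and three stereocentres form in one step, and C9 and C4 arrive at their final oxidation levels, so three endgame redox steps of the chosen plan are not needed. Chelation control relates C4 to C5 correctly.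
- Weak points: C2 is set by capture of a freely rotating, strongly stabilised benzylic cation, so 2,3-trans and 2,5-cis rest on small conformational preferences. Stoichiometric SnCl4 meets the cis-dihydrobenzofuran. A 4-methoxybenzyl cation is released among three electron-rich arenes. The α-alkoxy aldehyde is configurationally labile, and electron-rich styrenes oligomerise under Lewis acids.
- Comparison: in step count and redox economy Alternative 2 is clearly better. The chosen plan sets against it a catalytic Lewis acid at low temperature, a recombination in which the nucleophile is tethered and no free cation leaves the molecule, and C3 and C4 fixed afterwards by equilibration and a catalyst-controlled hydrogenation.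

**Alternative 3:** The cut is C2'–C3', made last. On the full skeleton, aryldiazoacetate A6 is converted by Rh2(S-PTTL)4 into a carbenoid that inserts into the benzylic C–H bond of the neighbouring guaiacylmethyl ether, giving cis ester A7.
- Merits: the insertion is dependable and cis-selective. The acid-sensitive cis-dihydrobenzofuran does not exist while the tetrahydrofuran is built, so the Lewis acid step need not be tuned around it and ring A needs no acyl group.
- Weak points: the carbenoid is generated on a substrate with four stereocentres, many activated C–H bonds and Lewis basic oxygens. The diazo group must be installed late, and a failure costs the whole sequence.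
- Comparison: the reaction type is the same as step 12 of the chosen plan, which runs it on a small achiral substrate where the catalyst alone decides and the product can be purified before coupling. Alternative 3 is better at shielding the cis ring from acid. The chosen plan answers with the pivalate on ring A and catalytic Me3SiOTf at low temperature.

Key step: step 16

Remark: tetrahydrofuran locants are O1, C2 (aryl), C3, C4, C5 (benzyl) throughout, also in compound names.
Remark: Rh2(S-PTTL)4 is assumed to induce the (2R,3S) cis ester 16, the sense it shows with simpler 2-(benzyloxy)phenyl diazoacetates; should the substituted substrate invert it, the (R)-configured catalyst would be used in the same way.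
Remark: methyl diazoacetate is used as a freshly prepared solution.

## Route

Step 1
Reactants: 1 3-O-methyl-L-DOPA, (S)-2-amino-3-(4-hydroxy-3-methoxyphenyl)propanoic acid
Product: 2 (S)-2-hydroxy-3-(4-hydroxy-3-methoxyphenyl)propanoic acid
Conditions: NaNO2, 1 M H2SO4, H2O, 0 °C → rt
Reagents that add atoms: water, O
Why: Diazotisation of the α-amino acid; the carboxylate expels N2 to an α-lactone that water opens, two inversions giving net retention at the future C5, as in the known conversion of tyrosine into its lactic acid.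

Step 2
Reactants: 2 (S)-2-hydroxy-3-(4-hydroxy-3-methoxyphenyl)propanoic acid
Product: 3 benzyl (S)-3-[4-(benzyloxy)-3-methoxyphenyl]-2-hydroxypropanoate
Conditions: BnBr (2.2 equiv), K2CO3, DMF, rt
Reagents that add atoms: benzyl bromide, BrCc1ccccc1
Why: Williamson-type O-alkylation; K2CO3 generates only carboxylate and phenoxide, so ester and aryl ether form while the secondary alcohol stays free.

Step 3
Reactants: 3 benzyl (S)-3-[4-(benzyloxy)-3-methoxyphenyl]-2-hydroxypropanoate
Product: 4 benzyl (S)-3-[4-(benzyloxy)-3-methoxyphenyl]-2-[(tert-butyldimethylsilyl)oxy]propanoate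
Conditions: TBSCl, imidazole, DMF, rt
Reagents that add atoms: tert-butyldimethylsilyl chloride, CC(C)(C)[Si](C)(C)Cl
Why: Imidazole-promoted silyl ether formation masks the alcohol for the hydride and organolithium steps.

Step 4
Reactants: 4 benzyl (S)-3-[4-(benzyloxy)-3-methoxyphenyl]-2-[(tert-butyldimethylsilyl)oxy]propanoate
Product: 6 (S)-{[1-(4-(benzyloxy)-3-methoxyphenyl)but-3-yn-2-yl]oxy}(tert-butyl)dimethylsilane, via aldehyde 5 (not isolated)
Conditions: i-Bu2AlH (1.2 equiv), CH2Cl2, −78 °C; then MeOH, K2CO3, dimethyl (1-diazo-2-oxopropyl)phosphonate, −78 °C → rt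
Reagents that add atoms: dimethyl (1-diazo-2-oxopropyl)phosphonate, COP(=O)(OC)C(=[N+]=[N-])C(C)=O
Why: Partial ester reduction to an aluminium hemiacetal stabilised by the α-silyloxy group, then Seyferth–Gilbert homologation with the Ohira–Bestmann reagent in the same flask; the mild carbonate medium and the avoided isolation protect the α-stereocentre of aldehyde 5.

Step 5
Reactants: 6 (S)-{[1-(4-(benzyloxy)-3-methoxyphenyl)but-3-yn-2-yl]oxy}(tert-butyl)dimethylsilane
Product: 7 methyl (S)-5-[4-(benzyloxy)-3-methoxyphenyl]-4-[(tert-butyldimethylsilyl)oxy]pent-2-ynoate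
Conditions: n-BuLi, THF, −78 °C; ClCO2Me, −78 → 0 °C
Reagents that add atoms: methyl chloroformate, COC(Cl)=O
Why: Deprotonation of the terminal alkyne and acylation of the lithium acetylide with a chloroformate, the standard alkynoate synthesis.

Step 6
Reactants: 7 methyl (S)-5-[4-(benzyloxy)-3-methoxyphenyl]-4-[(tert-butyldimethylsilyl)oxy]pent-2-ynoate
Product: 8 methyl (S)-5-[4-(benzyloxy)-3-methoxyphenyl]-4-hydroxypent-2-ynoate
Conditions: HF·pyridine, pyridine, THF, 0 °C → rt
Reagents that add atoms: none
Why: Fluoride-mediated desilylation under buffered, non-basic conditions, which spare the base-sensitive γ-hydroxy ynoate.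

Step 7
Reactants: 9 vanillin, 4-hydroxy-3-methoxybenzaldehyde
Product: 10 4-formyl-2-methoxyphenyl pivalate
Conditions: PivCl, Et3N, DMAP (cat.), CH2Cl2, 0 °C → rt
Reagents that add atoms: pivaloyl chloride, CC(C)(C)C(Cl)=O
Why: DMAP-catalysed acylation of the phenol; the acyl group later withholds para-oxygen donation from ring A.

Step 8
Reactants: 10 4-formyl-2-methoxyphenyl pivalate
Product: 11 4-(hydroxymethyl)-2-methoxyphenyl pivalate
Conditions: NaBH4, THF/MeOH, 0 °C
Reagents that add atoms: none
Why: Chemoselective borohydride reduction of the aldehyde; the hindered aryl pivalate survives brief exposure at 0 °C.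

Step 9
Reactants: 11 4-(hydroxymethyl)-2-methoxyphenyl pivalate; 12 5-iodovanillin, 4-hydroxy-3-iodo-5-methoxybenzaldehyde
Product: 13 4-[(4-formyl-2-iodo-6-methoxyphenoxy)methyl]-2-methoxyphenyl pivalate
Conditions: PPh3, DIAD, THF, 0 °C → rt
Reagents that add atoms: none
Why: Mitsunobu etherification; the acidic, doubly ortho-substituted phenol 12 is alkylated by the activated primary benzylic alcohol under neutral conditions that leave formyl group, iodide and pivalate untouched.

Step 10
Reactants: 13 4-[(4-formyl-2-iodo-6-methoxyphenoxy)methyl]-2-methoxyphenyl pivalate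
Product: 14 4-{[4-(1,3-dioxolan-2-yl)-2-iodo-6-methoxyphenoxy]methyl}-2-methoxyphenyl pivalate
Conditions: HOCH2CH2OH, HC(OEt)3, p-TsOH·H2O (cat.), CH2Cl2, rt
Reagents that add atoms: ethylene glycol, OCCO
Why: Acid-catalysed acetalisation with the orthoformate as water scavenger; the aldehyde must be masked before the hydride of step 13 and kept away from the carbenoid of step 12.

Step 11
Reactants: 14 4-{[4-(1,3-dioxolan-2-yl)-2-iodo-6-methoxyphenoxy]methyl}-2-methoxyphenyl pivalate
Product: 15 methyl 2-diazo-2-[5-(1,3-dioxolan-2-yl)-3-methoxy-2-{[3-methoxy-4-(pivaloyloxy)benzyl]oxy}phenyl]acetate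
Conditions: N2CHCO2Me, Pd(PPh3)4 (5 mol%), Ag2CO3 (0.5 equiv), Et3N, toluene, rt
Reagents that add atoms: methyl diazoacetate, COC(=O)C=[N+]=[N-]
Why: Palladium-catalysed cross-coupling of an aryl iodide with a diazoacetate with retention of the diazo group (oxidative addition, silver-assisted transfer of the diazo carbon, reductive elimination); mild base and room temperature tolerate acetal and pivalate.

Step 12
Reactants: 15 methyl 2-diazo-2-[5-(1,3-dioxolan-2-yl)-3-methoxy-2-{[3-methoxy-4-(pivaloyloxy)benzyl]oxy}phenyl]acetate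
Product: 16 methyl (2R,3S)-5-(1,3-dioxolan-2-yl)-7-methoxy-2-[3-methoxy-4-(pivaloyloxy)phenyl]-2,3-dihydrobenzofuran-3-carboxylate (cis)
Conditions: Rh2(S-PTTL)4 [dirhodium tetrakis(N-phthaloyl-(S)-tert-leucinate)] (1 mol%), toluene, −78 → −60 °C
Reagents that add atoms: none
Why: Dirhodium-carbenoid intramolecular 1,5 C–H insertion into the benzylic ether methylene; with this catalyst 2-(benzyloxy)phenyl diazoacetates give the cis ester kinetically, and the chiral carboxylate sphere selects the enantiotopic C–H bond, so C2' and C3' are both set by the catalyst.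

Step 13
Reactants: 16 methyl (2R,3S)-5-(1,3-dioxolan-2-yl)-7-methoxy-2-[3-methoxy-4-(pivaloyloxy)phenyl]-2,3-dihydrobenzofuran-3-carboxylate
Product: 17 4-[(2R,3R)-5-(1,3-dioxolan-2-yl)-3-(hydroxymethyl)-7-methoxy-2,3-dihydrobenzofuran-2-yl]-2-methoxyphenol (cis)
Conditions: LiAlH4, THF, −20 → 0 °C
Reagents that add atoms: none
Why: Hydride reduction of the ester with reductive loss of the aryl pivalate; reduction outpaces enolisation of the α-aryl ester, so the cis relationship is kept and C3' is no longer epimerisable, while the acetal is inert.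

Step 14
Reactants: 17 4-[(2R,3R)-5-(1,3-dioxolan-2-yl)-3-(hydroxymethyl)-7-methoxy-2,3-dihydrobenzofuran-2-yl]-2-methoxyphenol
Product: 19 4-[(2R,3R)-5-formyl-7-methoxy-3-[(pivaloyloxy)methyl]-2,3-dihydrobenzofuran-2-yl]-2-methoxyphenyl pivalate, via bis-pivalate acetal 18 (not isolated)
Conditions: PivCl (2.5 equiv), Et3N, DMAP (cat.), CH2Cl2, 0 °C → rt; then 1 M HCl, THF, rt
Reagents that add atoms: pivaloyl chloride, CC(C)(C)C(Cl)=O; water, O
Why: Double acylation of phenol and primary alcohol, then acid hydrolysis of the aryl dioxolane in the same flask; with ring A acylated the dilute acid cannot open the dihydrobenzofuran.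

Step 15
Reactants: 8 methyl (S)-5-[4-(benzyloxy)-3-methoxyphenyl]-4-hydroxypent-2-ynoate; 19 4-[(2R,3R)-5-formyl-7-methoxy-3-[(pivaloyloxy)methyl]-2,3-dihydrobenzofuran-2-yl]-2-methoxyphenyl pivalate
Product: 20 methyl (2Z)-2-[(2S,5S)-5-[4-(benzyloxy)-3-methoxybenzyl]-2-{(2R,3R)-7-methoxy-2-[3-methoxy-4-(pivaloyloxy)phenyl]-3-[(pivaloyloxy)methyl]-2,3-dihydrobenzofuran-5-yl}-1,3-dioxolan-4-ylidene]acetate
Conditions: t-BuOK (0.1 equiv), THF, −40 → 0 °C, 8 added slowly to 19 (1.1 equiv)
Reagents that add atoms: none
Why: Base-catalysed hemiacetalisation of the propargylic alkoxide with the aldehyde, then 5-exo-dig oxa-Michael addition of the hemiacetal alkoxide to the ynoate, a known route from γ-hydroxy alkynoates and aldehydes to 4-alkylidene-1,3-dioxolanes. Anti addition gives the Z enoate; the configuration of the new acetal carbon (drawn 2,5-cis) is of no consequence because step 16 planarises it.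

Step 16
Reactants: 20 methyl (2Z)-2-[(2S,5S)-5-[4-(benzyloxy)-3-methoxybenzyl]-2-{(2R,3R)-7-methoxy-2-[3-methoxy-4-(pivaloyloxy)phenyl]-3-[(pivaloyloxy)methyl]-2,3-dihydrobenzofuran-5-yl}-1,3-dioxolan-4-ylidene]acetate
Product: 21 methyl (2S,3R,5S)-5-[4-(benzyloxy)-3-methoxybenzyl]-2-{(2R,3R)-7-methoxy-2-[3-methoxy-4-(pivaloyloxy)phenyl]-3-[(pivaloyloxy)methyl]-2,3-dihydrobenzofuran-5-yl}-4-oxotetrahydrofuran-3-carboxylate
Conditions: Me3SiOTf (0.2 equiv), 2,6-di-tert-butyl-4-methylpyridine (0.05 equiv), CH2Cl2, −78 → −30 °C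
Reagents that add atoms: none
Why: Proposed new method: Me3SiOTf silylates the ester carbonyl of the vinylogous carbonate, the acetal C2–O3 bond ionises, and the aryl oxocarbenium ion (C2=O1) stays tied through O1–C5 to the silyl dienolate of a β-keto ester, which returns through C3 to form C2–C3 and release the silyl cation for the next turnover. The closest known reaction type is the Petasis–Ferrier rearrangement of 4-methylene-1,3-dioxolanes to tetrahydrofuran-3-ones; an ester on the enol ether carbon has not been carried through it, and it should make ionisation easier (better leaving group) and attack through carbon slower (stabilised nucleophile). The one ring formed, the tetrahydrofuran-4-one, closes in the 5-(enolendo)-endo-trig mode, the mode of the parent rearrangement, which is open to oxocarbenium electrophiles. C2 is controlled by C5: in the envelope transition state the benzyl group on C5 and the aryl group of the E-oxocarbenium ion both sit pseudoequatorial, which gives the 2,5-cis ring, and both acetal epimers and both enol ether geometries of 20 funnel into the same ion. C3 is under thermodynamic control, since it lies between ketone and ester, and settles trans to the aryl group on C2. The step needs recombination at carbon and not at oxygen, which the new C–C bond and the ketone make irreversible at low temperature, and it needs the acetal to ionise before the benzylic C2'–O1' bond of the cis-dihydrobenzofuran, which the pivalate on ring A secures by withholding para-oxygen donation. The hindered pyridine keeps the medium free of triflic acid so that ring C does not close on the oxocarbenium ion.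

Step 17
Reactants: 21 methyl (2S,3R,5S)-5-[4-(benzyloxy)-3-methoxybenzyl]-2-{(2R,3R)-7-methoxy-2-[3-methoxy-4-(pivaloyloxy)phenyl]-3-[(pivaloyloxy)methyl]-2,3-dihydrobenzofuran-5-yl}-4-oxotetrahydrofuran-3-carboxylate
Product: 22 methyl (2S,3S,4S,5S)-5-[4-(benzyloxy)-3-methoxybenzyl]-4-hydroxy-2-{(2R,3R)-7-methoxy-2-[3-methoxy-4-(pivaloyloxy)phenyl]-3-[(pivaloyloxy)methyl]-2,3-dihydrobenzofuran-5-yl}tetrahydrofuran-3-carboxylate
Conditions: H2 (50 atm), [RuCl(C6H6)((R)-BINAP)]Cl (2 mol%), CH2Cl2, 50 °C
Reagents that add atoms: none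
Why: Noyori hydrogenation of a cyclic β-keto ester with dynamic kinetic resolution: C3 epimerises through the enol and the divalent ruthenium catalyst reduces the ester-chelated ketone to the trans (anti) hydroxy ester. The (R) ligand is the one whose preferred face is also the face anti to the C5 benzyl group, so C4 is set by catalyst and C5 together and C3 is locked trans to both neighbours.

Step 18
Reactants: 22 methyl (2S,3S,4S,5S)-5-[4-(benzyloxy)-3-methoxybenzyl]-4-hydroxy-2-{(2R,3R)-7-methoxy-2-[3-methoxy-4-(pivaloyloxy)phenyl]-3-[(pivaloyloxy)methyl]-2,3-dihydrobenzofuran-5-yl}tetrahydrofuran-3-carboxylate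
Product: 23 (2S,3S,4S,5S)-5-[4-(benzyloxy)-3-methoxybenzyl]-2-[(2R,3R)-2-(4-hydroxy-3-methoxyphenyl)-3-(hydroxymethyl)-7-methoxy-2,3-dihydrobenzofuran-5-yl]-3-(hydroxymethyl)tetrahydrofuran-4-ol
Conditions: LiAlH4, THF, 0 °C → rt
Reagents that add atoms: none
Why: Hydride reduction of the β-hydroxy ester to the 1,3-diol with simultaneous reductive removal of both pivalates; no stereocentre is touched.

Step 19
Reactants: 23 (2S,3S,4S,5S)-5-[4-(benzyloxy)-3-methoxybenzyl]-2-[(2R,3R)-2-(4-hydroxy-3-methoxyphenyl)-3-(hydroxymethyl)-7-methoxy-2,3-dihydrobenzofuran-5-yl]-3-(hydroxymethyl)tetrahydrofuran-4-ol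
Product: 24 (2S,3S,4S,5S)-5-(4-hydroxy-3-methoxybenzyl)-2-[(2R,3R)-2-(4-hydroxy-3-methoxyphenyl)-3-(hydroxymethyl)-7-methoxy-2,3-dihydrobenzofuran-5-yl]-3-(hydroxymethyl)tetrahydrofuran-4-ol
Conditions: H2 (1 atm), Pd/C (10% palladium on carbon), EtOAc/MeOH, rt
Reagents that add atoms: none
Why: Hydrogenolysis of the single aryl benzyl ether, which should cleave much faster than the benzylic C–O bonds of the two heterocycles at 1 atm and room temperature.

## Compound list

1 | 3-O-methyl-L-DOPA, (S)-2-amino-3-(4-hydroxy-3-methoxyphenyl)propanoic acid | COc1cc(C[C@H](N)C(=O)O)ccc1O | starting material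
2 | (S)-2-hydroxy-3-(4-hydroxy-3-methoxyphenyl)propanoic acid | COc1cc(C[C@H](O)C(=O)O)ccc1O | intermediate
3 | benzyl (S)-3-[4-(benzyloxy)-3-methoxyphenyl]-2-hydroxypropanoate | COc1cc(C[C@H](O)C(=O)OCc2ccccc2)ccc1OCc1ccccc1 | intermediate
4 | benzyl (S)-3-[4-(benzyloxy)-3-methoxyphenyl]-2-[(tert-butyldimethylsilyl)oxy]propanoate | COc1cc(C[C@H](O[Si](C)(C)C(C)(C)C)C(=O)OCc2ccccc2)ccc1OCc1ccccc1 | intermediate
5 | (S)-3-[4-(benzyloxy)-3-methoxyphenyl]-2-[(tert-butyldimethylsilyl)oxy]propanal | COc1cc(C[C@H](O[Si](C)(C)C(C)(C)C)C=O)ccc1OCc1ccccc1 | intermediate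
6 | (S)-{[1-(4-(benzyloxy)-3-methoxyphenyl)but-3-yn-2-yl]oxy}(tert-butyl)dimethylsilane | COc1cc(C[C@H](O[Si](C)(C)C(C)(C)C)C#C)ccc1OCc1ccccc1 | intermediate
7 | methyl (S)-5-[4-(benzyloxy)-3-methoxyphenyl]-4-[(tert-butyldimethylsilyl)oxy]pent-2-ynoate | COc1cc(C[C@H](O[Si](C)(C)C(C)(C)C)C#CC(=O)OC)ccc1OCc1ccccc1 | intermediate
8 | methyl (S)-5-[4-(benzyloxy)-3-methoxyphenyl]-4-hydroxypent-2-ynoate | COc1cc(C[C@H](O)C#CC(=O)OC)ccc1OCc1ccccc1 | intermediate
9 | vanillin, 4-hydroxy-3-methoxybenzaldehyde | COc1cc(C=O)ccc1O | starting material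
10 | 4-formyl-2-methoxyphenyl pivalate | COc1cc(C=O)ccc1OC(=O)C(C)(C)C | intermediate
11 | 4-(hydroxymethyl)-2-methoxyphenyl pivalate | COc1cc(CO)ccc1OC(=O)C(C)(C)C | intermediate
12 | 5-iodovanillin, 4-hydroxy-3-iodo-5-methoxybenzaldehyde | COc1cc(C=O)cc(I)c1O | starting material
13 | 4-[(4-formyl-2-iodo-6-methoxyphenoxy)methyl]-2-methoxyphenyl pivalate | COc1cc(C=O)cc(I)c1OCc1ccc(OC(=O)C(C)(C)C)c(OC)c1 | intermediate
14 | 4-{[4-(1,3-dioxolan-2-yl)-2-iodo-6-methoxyphenoxy]methyl}-2-methoxyphenyl pivalate | COc1cc(C2OCCO2)cc(I)c1OCc1ccc(OC(=O)C(C)(C)C)c(OC)c1 | intermediate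
15 | methyl 2-diazo-2-[5-(1,3-dioxolan-2-yl)-3-methoxy-2-{[3-methoxy-4-(pivaloyloxy)benzyl]oxy}phenyl]acetate | COc1cc(C2OCCO2)cc(C(=[N+]=[N-])C(=O)OC)c1OCc1ccc(OC(=O)C(C)(C)C)c(OC)c1 | intermediate
16 | methyl (2R,3S)-5-(1,3-dioxolan-2-yl)-7-methoxy-2-[3-methoxy-4-(pivaloyloxy)phenyl]-2,3-dihydrobenzofuran-3-carboxylate (cis) | O1CCOC1c1cc(OC)c2c(c1)[C@H](C(=O)OC)[C@H](c1ccc(OC(=O)C(C)(C)C)c(OC)c1)O2 | intermediate
17 | 4-[(2R,3R)-5-(1,3-dioxolan-2-yl)-3-(hydroxymethyl)-7-methoxy-2,3-dihydrobenzofuran-2-yl]-2-methoxyphenol (cis) | O1CCOC1c1cc(OC)c2c(c1)[C@H](CO)[C@H](c1ccc(O)c(OC)c1)O2 | intermediate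
18 | 4-[(2R,3R)-5-(1,3-dioxolan-2-yl)-7-methoxy-3-[(pivaloyloxy)methyl]-2,3-dihydrobenzofuran-2-yl]-2-methoxyphenyl pivalate | O1CCOC1c1cc(OC)c2c(c1)[C@H](COC(=O)C(C)(C)C)[C@H](c1ccc(OC(=O)C(C)(C)C)c(OC)c1)O2 | intermediate
19 | 4-[(2R,3R)-5-formyl-7-methoxy-3-[(pivaloyloxy)methyl]-2,3-dihydrobenzofuran-2-yl]-2-methoxyphenyl pivalate | O=Cc1cc(OC)c2c(c1)[C@H](COC(=O)C(C)(C)C)[C@H](c1ccc(OC(=O)C(C)(C)C)c(OC)c1)O2 | intermediate
20 | methyl (2Z)-2-[(2S,5S)-5-[4-(benzyloxy)-3-methoxybenzyl]-2-{(2R,3R)-7-methoxy-2-[3-methoxy-4-(pivaloyloxy)phenyl]-3-[(pivaloyloxy)methyl]-2,3-dihydrobenzofuran-5-yl}-1,3-dioxolan-4-ylidene]acetate | COc1cc(C[C@@H]2O[C@H](c3cc(OC)c4c(c3)[C@H](COC(=O)C(C)(C)C)[C@H](c3ccc(OC(=O)C(C)(C)C)c(OC)c3)O4)O/C2=C\C(=O)OC)ccc1OCc1ccccc1 | intermediate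
21 | methyl (2S,3R,5S)-5-[4-(benzyloxy)-3-methoxybenzyl]-2-{(2R,3R)-7-methoxy-2-[3-methoxy-4-(pivaloyloxy)phenyl]-3-[(pivaloyloxy)methyl]-2,3-dihydrobenzofuran-5-yl}-4-oxotetrahydrofuran-3-carboxylate | COc1cc(C[C@@H]2O[C@H](c3cc(OC)c4c(c3)[C@H](COC(=O)C(C)(C)C)[C@H](c3ccc(OC(=O)C(C)(C)C)c(OC)c3)O4)[C@@H](C(=O)OC)C2=O)ccc1OCc1ccccc1 | intermediate
22 | methyl (2S,3S,4S,5S)-5-[4-(benzyloxy)-3-methoxybenzyl]-4-hydroxy-2-{(2R,3R)-7-methoxy-2-[3-methoxy-4-(pivaloyloxy)phenyl]-3-[(pivaloyloxy)methyl]-2,3-dihydrobenzofuran-5-yl}tetrahydrofuran-3-carboxylate | COc1cc(C[C@@H]2O[C@H](c3cc(OC)c4c(c3)[C@H](COC(=O)C(C)(C)C)[C@H](c3ccc(OC(=O)C(C)(C)C)c(OC)c3)O4)[C@@H](C(=O)OC)[C@@H]2O)ccc1OCc1ccccc1 | intermediate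
23 | (2S,3S,4S,5S)-5-[4-(benzyloxy)-3-methoxybenzyl]-2-[(2R,3R)-2-(4-hydroxy-3-methoxyphenyl)-3-(hydroxymethyl)-7-methoxy-2,3-dihydrobenzofuran-5-yl]-3-(hydroxymethyl)tetrahydrofuran-4-ol | COc1cc(C[C@@H]2O[C@H](c3cc(OC)c4c(c3)[C@H](CO)[C@H](c3ccc(O)c(OC)c3)O4)[C@@H](CO)[C@@H]2O)ccc1OCc1ccccc1 | intermediate
24 | (2S,3S,4S,5S)-5-(4-hydroxy-3-methoxybenzyl)-2-[(2R,3R)-2-(4-hydroxy-3-methoxyphenyl)-3-(hydroxymethyl)-7-methoxy-2,3-dihydrobenzofuran-5-yl]-3-(hydroxymethyl)tetrahydrofuran-4-ol | COc1cc(C[C@@H]2O[C@H](c3cc(OC)c4c(c3)[C@H](CO)[C@H](c3ccc(O)c(OC)c3)O4)[C@@H](CO)[C@@H]2O)ccc1O | target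

## Step count and risks

Total: 19 steps. Longest linear sequence: 13 steps (steps 7–19, from vanillin 9); the ring C branch (steps 1–6) joins at step 15.

**Step 16 (key step, new method).** Four processes may interfere:
- return of the enolate through oxygen, so that 20 only epimerises;
- closure of ring C on the oxocarbenium ion (a six-membered oxa-Pictet–Spengler cyclisation para to the ring C methoxy group);
- poor 2,5-cis selectivity, because envelope preferences in five-membered transition states are small;
- ionisation of the benzylic C2'–O1' bond if the medium turns protic.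

The fallback uses known chemistry and sets out from 3 and 19. Horner–Wadsworth–Emmons olefination of 19 (trimethyl phosphonoacetate, LiCl, DBU, MeCN) gives methyl (E)-3-{(2R,3R)-7-methoxy-2-[3-methoxy-4-(pivaloyloxy)phenyl]-3-[(pivaloyloxy)methyl]-2,3-dihydrobenzofuran-5-yl}acrylate F1. The sodium alkoxide of 3 (NaH, THF, 0 °C → rt) then adds to F1 (oxa-Michael) and the resulting ester enolate closes on the benzyl ester (Dieckmann condensation). This is the long-established route to 4-oxotetrahydrofuran-3-carboxylates, and C2 settles by reversible oxa-Michael addition. The fallback comes back to the route at 21.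

**Step 15.** Hemiacetal formation with an electron-rich aryl aldehyde is unfavourable. Intermolecular oxa-Michael oligomerisation of 8, base-induced isomerisation of the γ-hydroxy ynoate to a γ-oxo enoate (loss of C5), or acyl transfer from the aryl pivalate to an alkoxide may then outrun the cyclisation. The fallback sets out from 3 and 19. Saponification of 3 (LiOH, THF/H2O) gives (S)-3-[4-(benzyloxy)-3-methoxyphenyl]-2-hydroxypropanoic acid F2. Acid-catalysed condensation with 19 (p-TsOH, benzene, water removal) gives (2S,5S)-5-[4-(benzyloxy)-3-methoxybenzyl]-2-{(2R,3R)-7-methoxy-2-[3-methoxy-4-(pivaloyloxy)phenyl]-3-[(pivaloyloxy)methyl]-2,3-dihydrobenzofuran-5-yl}-1,3-dioxolan-4-one F3. Wittig olefination of this activated lactone carbonyl with Ph3P=CHCO2Me (toluene, 110 °C) returns to the route at 20; enoate geometry and acetal configuration again do not matter.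

**Step 17.** The ketone is flanked by two substituted carbons, so hydrogenation may be slow, and substrate bias or chelation through the ring oxygen may override the catalyst, giving the wrong face at C4 or the cis hydroxy ester. The fallback sets out from 21 and changes the order of reductions.
- Silylation (TBSOTf, Et3N, CH2Cl2) gives methyl (2R,5S)-5-[4-(benzyloxy)-3-methoxybenzyl]-4-[(tert-butyldimethylsilyl)oxy]-2-{(2R,3R)-7-methoxy-2-[3-methoxy-4-(pivaloyloxy)phenyl]-3-[(pivaloyloxy)methyl]-2,3-dihydrobenzofuran-5-yl}-2,5-dihydrofuran-3-carboxylate F4.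
- Excess i-Bu2AlH (CH2Cl2, −78 °C) reduces the ester and removes both pivalates to give 4-[(2R,3R)-5-{(2R,5S)-5-[4-(benzyloxy)-3-methoxybenzyl]-4-[(tert-butyldimethylsilyl)oxy]-3-(hydroxymethyl)-2,5-dihydrofuran-2-yl}-3-(hydroxymethyl)-7-methoxy-2,3-dihydrobenzofuran-2-yl]-2-methoxyphenol F5.
- Buffered fluoride (HF·pyridine, pyridine, THF) unveils the ketone, which is left to equilibrate at C3, giving (2S,3R,5S)-5-[4-(benzyloxy)-3-methoxybenzyl]-2-[(2R,3R)-2-(4-hydroxy-3-methoxyphenyl)-3-(hydroxymethyl)-7-methoxy-2,3-dihydrobenzofuran-5-yl]-3-(hydroxymethyl)tetrahydrofuran-4-one F6.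
- Evans–Saksena reduction (Me4NBH(OAc)3, AcOH/MeCN, −20 °C) delivers hydride from the face of the hydroxymethyl group and returns to the route at 23.

**Step 11.** The crowded ortho-alkoxy aryl iodide may undergo oxidative addition or diazo transfer slowly, so that palladium-carbene decomposition of the diazoacetate takes over. The fallback sets out from 14. Negishi-type coupling with the Reformatsky reagent BrZnCH2CO2Me (Pd(dba)2, P(t-Bu)3, THF) gives methyl 2-[5-(1,3-dioxolan-2-yl)-3-methoxy-2-{[3-methoxy-4-(pivaloyloxy)benzyl]oxy}phenyl]acetate F7. Regitz diazo transfer (4-acetamidobenzenesulfonyl azide, DBU, MeCN) returns to the route at 15.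

**Step 12.** The methoxy group flanking the ether oxygen and the less electron-rich ring A may slow the insertion and erode enantioselectivity, or let carbene dimerisation compete. The fallback sets out from 14 and adds auxiliary control and a separation.
- Coupling as in step 11 but with menthyl diazoacetate (one enantiomer, selected to match the dirhodium catalyst) gives menthyl 2-diazo-2-[5-(1,3-dioxolan-2-yl)-3-methoxy-2-{[3-methoxy-4-(pivaloyloxy)benzyl]oxy}phenyl]acetate F8.
- Insertion with Rh2(S-PTTL)4 gives menthyl (2R,3S)-5-(1,3-dioxolan-2-yl)-7-methoxy-2-[3-methoxy-4-(pivaloyloxy)phenyl]-2,3-dihydrobenzofuran-3-carboxylate F9. Its stereoisomers are diastereomers and can be removed by chromatography or crystallisation.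
- LiAlH4 reduction returns to the route at 17.

## Further compounds

F1 | step 16 | methyl (E)-3-{(2R,3R)-7-methoxy-2-[3-methoxy-4-(pivaloyloxy)phenyl]-3-[(pivaloyloxy)methyl]-2,3-dihydrobenzofuran-5-yl}acrylate | COC(=O)/C=C/c1cc(OC)c2c(c1)[C@H](COC(=O)C(C)(C)C)[C@H](c1ccc(OC(=O)C(C)(C)C)c(OC)c1)O2
F2 | step 15 | (S)-3-[4-(benzyloxy)-3-methoxyphenyl]-2-hydroxypropanoic acid | COc1cc(C[C@H](O)C(=O)O)ccc1OCc1ccccc1
F3 | step 15 | (2S,5S)-5-[4-(benzyloxy)-3-methoxybenzyl]-2-{(2R,3R)-7-methoxy-2-[3-methoxy-4-(pivaloyloxy)phenyl]-3-[(pivaloyloxy)methyl]-2,3-dihydrobenzofuran-5-yl}-1,3-dioxolan-4-one | COc1cc(C[C@@H]2O[C@H](c3cc(OC)c4c(c3)[C@H](COC(=O)C(C)(C)C)[C@H](c3ccc(OC(=O)C(C)(C)C)c(OC)c3)O4)OC2=O)ccc1OCc1ccccc1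
F4 | step 17 | methyl (2R,5S)-5-[4-(benzyloxy)-3-methoxybenzyl]-4-[(tert-butyldimethylsilyl)oxy]-2-{(2R,3R)-7-methoxy-2-[3-methoxy-4-(pivaloyloxy)phenyl]-3-[(pivaloyloxy)methyl]-2,3-dihydrobenzofuran-5-yl}-2,5-dihydrofuran-3-carboxylate (2,5-cis) | COc1cc(C[C@@H]2O[C@H](c3cc(OC)c4c(c3)[C@H](COC(=O)C(C)(C)C)[C@H](c3ccc(OC(=O)C(C)(C)C)c(OC)c3)O4)C(C(=O)OC)=C2O[Si](C)(C)C(C)(C)C)ccc1OCc1ccccc1
F5 | step 17 | 4-[(2R,3R)-5-{(2R,5S)-5-[4-(benzyloxy)-3-methoxybenzyl]-4-[(tert-butyldimethylsilyl)oxy]-3-(hydroxymethyl)-2,5-dihydrofuran-2-yl}-3-(hydroxymethyl)-7-methoxy-2,3-dihydrobenzofuran-2-yl]-2-methoxyphenol | COc1cc(C[C@@H]2O[C@H](c3cc(OC)c4c(c3)[C@H](CO)[C@H](c3ccc(O)c(OC)c3)O4)C(CO)=C2O[Si](C)(C)C(C)(C)C)ccc1OCc1ccccc1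
F6 | step 17 | (2S,3R,5S)-5-[4-(benzyloxy)-3-methoxybenzyl]-2-[(2R,3R)-2-(4-hydroxy-3-methoxyphenyl)-3-(hydroxymethyl)-7-methoxy-2,3-dihydrobenzofuran-5-yl]-3-(hydroxymethyl)tetrahydrofuran-4-one | COc1cc(C[C@@H]2O[C@H](c3cc(OC)c4c(c3)[C@H](CO)[C@H](c3ccc(O)c(OC)c3)O4)[C@@H](CO)C2=O)ccc1OCc1ccccc1
F7 | step 11 | methyl 2-[5-(1,3-dioxolan-2-yl)-3-methoxy-2-{[3-methoxy-4-(pivaloyloxy)benzyl]oxy}phenyl]acetate | COc1cc(C2OCCO2)cc(CC(=O)OC)c1OCc1ccc(OC(=O)C(C)(C)C)c(OC)c1
F8 | step 12 | menthyl 2-diazo-2-[5-(1,3-dioxolan-2-yl)-3-methoxy-2-{[3-methoxy-4-(pivaloyloxy)benzyl]oxy}phenyl]acetate (the structures of F8 and F9 do not show the hand of the menthyl group) | COc1cc(C2OCCO2)cc(C(=[N+]=[N-])C(=O)OC2CC(C)CCC2C(C)C)c1OCc1ccc(OC(=O)C(C)(C)C)c(OC)c1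
F9 | step 12 | menthyl (2R,3S)-5-(1,3-dioxolan-2-yl)-7-methoxy-2-[3-methoxy-4-(pivaloyloxy)phenyl]-2,3-dihydrobenzofuran-3-carboxylate | O1CCOC1c1cc(OC)c2c(c1)[C@H](C(=O)OC3CC(C)CCC3C(C)C)[C@H](c1ccc(OC(=O)C(C)(C)C)c(OC)c1)O2
A1 | alternative 1 | (S)-2-[4-(benzyloxy)-3-methoxyphenyl]-6-bromo-3-diazo-8-methoxychroman-4-one | Brc1cc(OC)c2c(c1)C(=O)C(=[N+]=[N-])[C@H](c1ccc(OCc3ccccc3)c(OC)c1)O2
A2 | alternative 1 | methyl (2R,3S)-2-[4-(benzyloxy)-3-methoxyphenyl]-5-bromo-7-methoxy-2,3-dihydrobenzofuran-3-carboxylate (cis) | Brc1cc(OC)c2c(c1)[C@H](C(=O)OC)[C@H](c1ccc(OCc3ccccc3)c(OC)c1)O2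
A3 | alternative 2 | (S)-3-[4-(benzyloxy)-3-methoxyphenyl]-2-[(4-methoxybenzyl)oxy]propanal | COc1cc(C[C@H](OCc2ccc(OC)cc2)C=O)ccc1OCc1ccccc1
A4 | alternative 2 | 4-[(2R,3R)-3-[(benzyloxy)methyl]-7-methoxy-5-{(E)-3-[(triisopropylsilyl)oxy]prop-1-en-1-yl}-2,3-dihydrobenzofuran-2-yl]-2-methoxyphenyl pivalate | CC(C)[Si](OC/C=C/c1cc(OC)c2c(c1)[C@H](COCc1ccccc1)[C@H](c1ccc(OC(=O)C(C)(C)C)c(OC)c1)O2)(C(C)C)C(C)C
A5 | alternative 2 | 2-aryl-5-benzyl-3-(triisopropylsilyloxymethyl)tetrahydrofuran-4-ol with the ring configuration of 24, ring A as pivalate, ring C and the C3' hydroxymethyl group as benzyl ethers | COc1cc(C[C@@H]2O[C@H](c3cc(OC)c4c(c3)[C@H](COCc3ccccc3)[C@H](c3ccc(OC(=O)C(C)(C)C)c(OC)c3)O4)[C@@H](CO[Si](C(C)C)(C(C)C)C(C)C)[C@@H]2O)ccc1OCc1ccccc1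
A6 | alternative 3 | full-skeleton methyl aryldiazoacetate: ring B carries the diazoacetate next to the 4-(benzyloxy)-3-methoxybenzyl ether, tetrahydrofuran configured as in 24 with both hydroxyl groups as tert-butyldimethylsilyl ethers, ring C as benzyl ether | COc1cc(C[C@@H]2O[C@H](c3cc(OC)c(OCc4ccc(OCc5ccccc5)c(OC)c4)c(c3)C(=[N+]=[N-])C(=O)OC)[C@@H](CO[Si](C)(C)C(C)(C)C)[C@@H]2O[Si](C)(C)C(C)(C)C)ccc1OCc1ccccc1
A7 | alternative 3 | full-skeleton methyl cis-(2R,3S)-dihydrobenzofuran-3-carboxylate, tetrahydrofuran configured as in 24 with both hydroxyl groups as tert-butyldimethylsilyl ethers, rings A and C as benzyl ethers | COc1cc(C[C@@H]2O[C@H](c3cc(OC)c4c(c3)[C@H](C(=O)OC)[C@H](c3ccc(OCc5ccccc5)c(OC)c3)O4)[C@@H](CO[Si](C)(C)C(C)(C)C)[C@@H]2O[Si](C)(C)C(C)(C)C)ccc1OCc1ccccc1
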